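(Readings and results are simulated on assumed constants; the scatter is artificial.)

A dosed flask's clock overstates what its starting material has been through: a portion fed late has stood for less time than one fed early. For a steady feed, the average stay is the time less half the feed.

common to all: reagent in the second phase 0.396 M
- north-west: starting material 0.16 M (fed, over 5.0 min); protic impurity 0.044 M; temperature −45 °C; run made earlier; the fed solution adds 0.25 times the starting volume
- east: starting material 0.58 M (fed, over 5.0 min); protic impurity 0.044 M; temperature −20 °C; run made earlier; the fed solution adds 0.25 times the starting volume
- dusk: starting material 0.22 M (fed, over 5.0 min); protic impurity 0.0440 M; temperature 0 °C; the fed solution adds 0.25 times the starting volume; time 8.0 min; volume of the second phase over the first 1.0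
- summer: starting material 0.80 M; protic impurity 0.0440 M; temperature −40 °C; everything together at the start, the whole solution of starting material included, so that from the start the volume is larger by 0.25 times the starting volume; time 8.0 min; volume of the second phase over the first 1.0

- north-west (time / min: target / %): 10.0: 3.4; 20.0: 9.6; 30.0: 13.2; 40.0: 18.1; 50.0: 21.0; 60.0: 24.4
- east (time / min: target / %): 2.50: 1.7; 5.00: 6.4; 8.00: 16.7; 10.0: 20.5; 15.0: 30.7

(standard deviation of a reading: 0.5 percentage points)

1. the flask that ends with the higher amount of target, in percent of the starting material charged, or "neither" when 2 percentage points or less lies between them (dusk / summer / neither)
2. final target, as a percentage of the starting material charged, in dusk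
3. final target, as a percentage of the starting material charged, in summer

- charges are per starting volume, the dose included; the dosed solution carries all of it
- in the second phase: reagent in the second phase; everything else is in the first
- charges count per volume of the first phase; a concentration in a rate is the amount of a species over the volume of its own phase; every rate counts per litre of the first phase
- the earlier runs hold the two phases in the same ratio of volumes as the flask asked about
- percentages count the whole charge, also what has not yet gone in
- a reading or a percentage of target counts all its forms, free or not

The last reading of each run, taken as first order over its average stay, gives a pseudo-first-order constant. The north-west run's 24.4% gives 0.00486 min⁻¹, and the east run's 30.7% gives 0.0293 min⁻¹. Together they read as an activation energy of 34.5 kJ mol⁻¹, although the two runs differ in charge as well as temperature. That reading puts the constant at 0.0975 min⁻¹ in dusk and 0.00719 min⁻¹ in summer.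

In dusk the reckoned target curve starts flat and bends upward while the feed runs. The knee comes at 5.0 min, when the slope stops growing. By then the average stay is half the feed, which gives 0.244 turnovers and a target fraction of 21.6%.

At 8.0 min, the turnovers, meaning the constant times the average stay, reach 0.536, and the fraction reaches 41.5%.

Summer has its whole charge in from the start, so its average stay is the full time. It counts 0.0575 turnovers, which gives 5.59%.

The forecast names dusk, with 40% in dusk and 6% in summer: “Dusk wins clearly”. The reckoning here stands slightly higher in dusk and slightly lower in summer.

The flasks give dusk as the higher, with 44.0% in dusk and 4.75% in summer.

    reagent in the reaction phase ⇌ reagent in the second phase, rate k1*([reagent in the reaction phase] - [reagent in the second phase]/K1) per volume of the first phase (partition coefficient = 1.50, kL = 0.00260 s⁻¹)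
    starting material + reagent in the reaction phase → target (k = 0.0380 M⁻¹ s⁻¹, Ea = 44.0 kJ mol⁻¹)
    starting material + protic impurity → quenched substrate (k = 0.700 M⁻¹ s⁻¹, Ea = 49.0 kJ mol⁻¹)
    crystals ⇌ target, rate k4*(cs4 - [target]) while solid is left; crystals form when [target] > cs4 (solubility = 0.0720 M, k = 0.640 s⁻¹)
    (constants at 0 °C)

Read back as turnovers, dusk's result is 0.580 against the 0.536 counted, and summer's is 0.0487 against 0.0575. The summer neighbour with 0.32 M of starting material counts the same 0.0575 turnovers and ends at 4.86%. At 8.00 min in summer, the step to target gives starting material a half-life of 78 min, ten times the time the flask has run. Starting material still stands at 89.8% of its charge.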